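**Plan**
- Cuts: the four O–benzyl bonds of a protected target come off first. One retrosynthetic move then cuts the C3–C4 bond (acetoxy carbon to central CH2), the C5–H bond and the O3–acetyl bond. This aldol–Tishchenko retron leads to an aldehyde (C1–C3 arm), a methyl ketone (C4–C7 arm) and acetaldehyde.
- Enabling feature: the anti pair of O-acetyl on C3 and free OH on C5 across the C4 methylene, with the ester on the aldehyde-derived oxygen and the free OH on the ketone-derived carbon. The parent 3,5-diol has a twofold axis through C4 and two identical 2-(3,4-dioxyphenyl)ethyl arms, so an O3 to O5 acetyl shift is degenerate and both partners come from one Weinreb amide.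
- Forward order: dihydrocaffeic acid is tribenzylated and converted to the Weinreb amide. The amide is split into aldehyde and methyl ketone, and the chain is joined at C3–C4 with acetaldehyde in one telescoped three-component operation. Hydrogenolysis ends the route, and no ring is formed.
- Stereochemistry: C3 comes from the isopinocampheyl ligands of the boron enolate. C5 comes from 1,3-anti intramolecular hydride delivery out of the samarium-bound acetaldehyde hemiacetal. No later step touches either centre.

Key step: step 5

Note: target numbering (C1–C7, acetoxy on C3) is used in the text for all chain atoms.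
Assumption: with methyl ketone enolates, (+)-Ipc2BCl (made from (−)-α-pinene) is taken to favour Si-face attack on an unbranched aldehyde. If the aldol proves to be S, (−)-Ipc2BCl takes its place and nothing else changes.

**Step 1**
Reactants: 1 3-(3,4-dihydroxyphenyl)propanoic acid
Product: 2 benzyl 3-[3,4-bis(benzyloxy)phenyl]propanoate
Conditions: BnBr, K2CO3, DMF, 60 °C
Reagents that add atoms: benzyl bromide BrCc1ccccc1
Why: Williamson etherification of both phenols and SN2 esterification of the carboxylate run together under carbonate base, and no stereocentre is involved.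

**Step 2**
Reactants: 2 benzyl 3-[3,4-bis(benzyloxy)phenyl]propanoate
Product: 3 3-[3,4-bis(benzyloxy)phenyl]-N-methoxy-N-methylpropanamide
Conditions: MeNH(OMe)·HCl, iPrMgCl, THF, −20 to 0 °C
Reagents that add atoms: N,O-dimethylhydroxylamine hydrochloride CNOC.Cl
Why: Aminolysis of the ester by the magnesium amide made in the flask (Weinreb amide synthesis from an ester) should stop at the amide, and the aryl benzyl ethers are inert to the Grignard base.

**Step 3**
Reactants: 3 3-[3,4-bis(benzyloxy)phenyl]-N-methoxy-N-methylpropanamide
Product: 4 3-[3,4-bis(benzyloxy)phenyl]propanal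
Conditions: iBu2AlH, THF, −78 °C; aq. potassium sodium tartrate
Reagents that add atoms: none
Why: In the Weinreb amide reduction, chelation in the tetrahedral adduct blocks a second hydride transfer until the aqueous quench releases the aldehyde.

**Step 4**
Reactants: 3 3-[3,4-bis(benzyloxy)phenyl]-N-methoxy-N-methylpropanamide
Product: 5 4-[3,4-bis(benzyloxy)phenyl]butan-2-one
Conditions: MeMgBr, THF, 0 °C; 1 M HCl
Reagents that add atoms: methylmagnesium bromide C[Mg]Br
Why: In the Weinreb ketone synthesis, the chelated adduct resists a second addition, so the methyl ketone should form cleanly on work-up.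

**Step 5**
Reactants: 4 3-[3,4-bis(benzyloxy)phenyl]propanal (limiting), 5 4-[3,4-bis(benzyloxy)phenyl]butan-2-one, 6 acetaldehyde
Product: 11 (3R,5R)-1,7-bis[3,4-bis(benzyloxy)phenyl]-5-hydroxyheptan-3-yl acetate, via enol borinate 7 (not isolated), via boron aldolate 8 (not isolated), via aldol 9 (not isolated), via hemiacetal 10 (not isolated)
Conditions: 5, (+)-Ipc2BCl, Et3N, Et2O, 0 °C; 4, −78 to −25 °C; HOCH2CH2NH2 (1 equiv per boron), 0 °C, solids filtered off under Ar; THF, 6 (excess), SmI2 (30 mol %), −10 °C
Reagents that add atoms: none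
Why: (+)-Ipc2BCl/Et3N enolises 5 on its methyl side to enol borinate 7, which adds to aldehyde 4 through a cyclic boron-centred transition state and forms the C3–C4 bond irreversibly as boron aldolate 8 (asymmetric boron aldol of a methyl ketone, Paterson aldol). The isopinocampheyl ligands on boron are the control element for C3 and should direct attack to the Si face of 4, which gives the R configuration. Ethanolamine removes boron as an insoluble tetracoordinate chelate and frees aldol 9, whose hydroxyl adds to acetaldehyde 6 to give hemiacetal 10, held as an alkoxide on the trivalent samarium species that SmI2 and 6 generate. With samarium bridging the hemiacetal oxygen and the C5 carbonyl oxygen in a chair-like array, the hemiacetal hydrogen passes intramolecularly to C5 (Evans–Tishchenko reduction, the closest known reaction type for this stage), so the C3 centre controls C5 (R) and the acetyl group ends on O3 only. No ring of the product is closed. The step needs methyl over methylene enolisation, cross- over self-aldol addition and acetaldehyde as the sole hydride donor, and these are secured by the bulk of the Ipc ligands, by preforming the enolate before 4 is added at −78 °C and by using 4 as the limiting partner so that none is left for the samarium stage.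

**Step 6**
Reactants: 11 (3R,5R)-1,7-bis[3,4-bis(benzyloxy)phenyl]-5-hydroxyheptan-3-yl acetate
Product: 12 (3R,5R)-1,7-bis(3,4-dihydroxyphenyl)-5-hydroxyheptan-3-yl acetate
Conditions: H2 (1 atm), 10% Pd/C, EtOAc/THF, rt; filtration and concentration under Ar
Reagents that add atoms: none
Why: Neutral hydrogenolysis of the four aryl benzyl ethers over palladium should leave the secondary acetate, the secondary alcohol and both stereocentres untouched, and any O3 to O5 acetyl shift would regenerate the same compound.

**Compound list**
1 | 3-(3,4-dihydroxyphenyl)propanoic acid (dihydrocaffeic acid) | O=C(O)CCc1ccc(O)c(O)c1 | starting material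
2 | benzyl 3-[3,4-bis(benzyloxy)phenyl]propanoate | O=C(CCc1ccc(OCc2ccccc2)c(OCc2ccccc2)c1)OCc1ccccc1 | intermediate
3 | 3-[3,4-bis(benzyloxy)phenyl]-N-methoxy-N-methylpropanamide | CON(C)C(=O)CCc1ccc(OCc2ccccc2)c(OCc2ccccc2)c1 | intermediate
4 | 3-[3,4-bis(benzyloxy)phenyl]propanal | O=CCCc1ccc(OCc2ccccc2)c(OCc2ccccc2)c1 | intermediate
5 | 4-[3,4-bis(benzyloxy)phenyl]butan-2-one | CC(=O)CCc1ccc(OCc2ccccc2)c(OCc2ccccc2)c1 | intermediate
6 | acetaldehyde | CC=O | starting material
7 | 4-[3,4-bis(benzyloxy)phenyl]but-1-en-2-yl diisopinocampheylborinate (enol borinate) | C=C(CCc1ccc(OCc2ccccc2)c(OCc2ccccc2)c1)OB([C@H]1C[C@H]2C[C@@H]([C@@H]1C)C2(C)C)[C@H]1C[C@H]2C[C@@H]([C@@H]1C)C2(C)C | intermediate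
8 | O-diisopinocampheylboryl derivative of 9 (boron aldolate) | B(O[C@H](CCc1ccc(OCc2ccccc2)c(OCc2ccccc2)c1)CC(=O)CCc1ccc(OCc2ccccc2)c(OCc2ccccc2)c1)([C@H]1C[C@H]2C[C@@H]([C@@H]1C)C2(C)C)[C@H]1C[C@H]2C[C@@H]([C@@H]1C)C2(C)C | intermediate
9 | (5R)-1,7-bis[3,4-bis(benzyloxy)phenyl]-5-hydroxyheptan-3-one (aldol) | O[C@H](CCc1ccc(OCc2ccccc2)c(OCc2ccccc2)c1)CC(=O)CCc1ccc(OCc2ccccc2)c(OCc2ccccc2)c1 | intermediate
10 | O-(1-hydroxyethyl) derivative of 9 (acetaldehyde hemiacetal, present as its samarium alkoxide) | CC(O)O[C@H](CCc1ccc(OCc2ccccc2)c(OCc2ccccc2)c1)CC(=O)CCc1ccc(OCc2ccccc2)c(OCc2ccccc2)c1 | intermediate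
11 | (3R,5R)-1,7-bis[3,4-bis(benzyloxy)phenyl]-5-hydroxyheptan-3-yl acetate | CC(=O)O[C@H](CCc1ccc(OCc2ccccc2)c(OCc2ccccc2)c1)C[C@H](O)CCc1ccc(OCc2ccccc2)c(OCc2ccccc2)c1 | intermediate
12 | (3R,5R)-1,7-bis(3,4-dihydroxyphenyl)-5-hydroxyheptan-3-yl acetate | CC(=O)O[C@H](CCc1ccc(O)c(O)c1)C[C@H](O)CCc1ccc(O)c(O)c1 | target

**Step count**
- Total steps: 6.
- Longest linear sequence: 5 (steps 1, 2, 3 or 4, 5, 6).

**Steps most likely to fail**

Step 5.
- What may go wrong: the Ipc ligands may discriminate the aldehyde faces only weakly when an unbranched methyl ketone enolate meets an unbranched aldehyde, which would erode enantiomeric purity for the rest of the route. Amine or boron residues carried through the filtration may also deactivate the samarium catalyst.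
- The fallback sets out from 4 and comes back at 9. It replaces reagent control by a resolved epoxide and a polarity-reversed acyl anion.
- Aldehyde 4 is treated with dimethylsulfonium methylide (Me3SI, NaH, DMSO/THF; Corey–Chaykovsky reaction) to give racemic 2-{2-[3,4-bis(benzyloxy)phenyl]ethyl}oxirane F1.
- Hydrolytic kinetic resolution follows with (R,R)-N,N'-bis(3,5-di-tert-butylsalicylidene)cyclohexane-1,2-diaminocobalt acetate (trivalent cobalt) and 0.55 equiv of water. It should leave (2R)-2-{2-[3,4-bis(benzyloxy)phenyl]ethyl}oxirane F2 beside the separable (2S)-4-[3,4-bis(benzyloxy)phenyl]butane-1,2-diol F3.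
- A second portion of 4 with propane-1,3-dithiol and BF3·OEt2 gives 2-{2-[3,4-bis(benzyloxy)phenyl]ethyl}-1,3-dithiane F4.
- Lithiated F4 (n-BuLi, THF, −30 °C) opens F2 at its CH2 to give (2R)-4-[3,4-bis(benzyloxy)phenyl]-1-(2-{2-[3,4-bis(benzyloxy)phenyl]ethyl}-1,3-dithian-2-yl)butan-2-ol F5.
- MeI/CaCO3 in aqueous MeCN unmasks aldol 9, which is now isolated and purified. The samarium stage of step 5 alone (6, SmI2, THF, −10 °C) then carries it to 11.

Step 6.
- What may go wrong: the two catechols may oxidise in air during filtration and concentration. The catechol product may foul the catalyst so that the last benzyl ethers cleave slowly. The acetate may solvolyse if an alcohol cosolvent becomes necessary.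
- The fallback sets out from 11 and comes back at 12. It is a non-reductive debenzylation with BCl3 and pentamethylbenzene as cation scavenger in CH2Cl2 at −78 °C, quenched with MeOH. No compound outside the list arises (F0).

Step 3.
- What may go wrong: early collapse of the tetrahedral adduct may cause over-reduction, and the unbranched aldehyde may be lost by self-condensation on handling.
- The fallback sets out from 2 and comes back at 4. Full reduction of the ester with LiAlH4 (THF, 0 °C) gives 3-[3,4-bis(benzyloxy)phenyl]propan-1-ol F6. Oxidation with Dess–Martin periodinane (CH2Cl2, NaHCO3) just before use then gives 4.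

**Further compounds**
F1 | step 5 | racemic 2-{2-[3,4-bis(benzyloxy)phenyl]ethyl}oxirane | C1OC1CCc1ccc(OCc2ccccc2)c(OCc2ccccc2)c1
F2 | step 5 | (2R)-2-{2-[3,4-bis(benzyloxy)phenyl]ethyl}oxirane | C1O[C@@H]1CCc1ccc(OCc2ccccc2)c(OCc2ccccc2)c1
F3 | step 5 | (2S)-4-[3,4-bis(benzyloxy)phenyl]butane-1,2-diol | OC[C@@H](O)CCc1ccc(OCc2ccccc2)c(OCc2ccccc2)c1
F4 | step 5 | 2-{2-[3,4-bis(benzyloxy)phenyl]ethyl}-1,3-dithiane | C1CSC(CCc2ccc(OCc3ccccc3)c(OCc3ccccc3)c2)SC1
F5 | step 5 | (2R)-4-[3,4-bis(benzyloxy)phenyl]-1-(2-{2-[3,4-bis(benzyloxy)phenyl]ethyl}-1,3-dithian-2-yl)butan-2-ol | O[C@H](CCc1ccc(OCc2ccccc2)c(OCc2ccccc2)c1)CC1(CCc2ccc(OCc3ccccc3)c(OCc3ccccc3)c2)SCCCS1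
F6 | step 3 | 3-[3,4-bis(benzyloxy)phenyl]propan-1-ol | OCCCc1ccc(OCc2ccccc2)c(OCc2ccccc2)c1
F0 | step 6 | none | none
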